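**Plan**

1. Cuts (furo[3,4-c]furan numbering C1–O2–C3–C3a–C4–O5–C6–C6a; OH on C3a, aryl groups on C3 and C6). First cut C3–C3a in the oxolane C1/O2/C3/C3a/C6a, which turns C3a–OH into a ketone and C3 into the CH2 of a veratryl (3,4-dimethoxybenzyl) ether. Then cut O5–C4 of the other oxolane, then C6–C6a.
2. Enabling feature: the tertiary carbinol C3a is bonded directly to the benzylic ether carbon C3, and O2 sits γ to C3a. An excited C3a=O group therefore finds no γ-hydrogen and can only take the δ-hydrogen at C3, which is benzylic and α to oxygen. Collapse of the 1,5-biradical gives the ring, the C–C bond, the tertiary alcohol and two stereocentres at once.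
3. Forward: (Z)-butenediol is etherified twice, which places all 22 carbons in one symmetric ether. An asymmetric [2,3]-Wittig shift joins C6–C6a. Epoxidation and 5-endo opening close the oxolane C3a/C4/O5/C6/C6a, oxidation gives the 4,5-cis oxolan-3-one, and light closes the second oxolane last.
4. Stereochemistry: the C6/C6a relation (syn, later cis, i.e. endo aryl) comes from the Z-alkene in the concerted shift, and the absolute sense from a chiral bis(oxazoline) on lithium. C3a comes from the tether (cis fusion only). C3 comes from the exo preference of the aryl group in the biradical closure.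

Key step: step 6

Assumption: the (S,S)-ligand is taken to deliver the (1R,2R) alcohol. If the sense of induction is the opposite, the equally available (R,R)-ligand is used and nothing else changes.

**Step 1**
Reactants: 1 (Z)-but-2-ene-1,4-diol; 2 3,4-dimethoxybenzyl chloride (veratryl chloride, two equivalents)
Product: 3 (Z)-1,4-bis[(3,4-dimethoxybenzyl)oxy]but-2-ene
Conditions: NaH, Bu4NI (cat.), THF/DMF, 0 °C to rt
Reagents that add atoms: none
Why: Double Williamson etherification of a primary allylic diol with a reactive benzylic chloride under iodide catalysis is routine, creates no stereocentre, leaves the Z-alkene untouched and places all 22 carbon atoms of the target in one symmetric molecule.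

**Step 2**
Reactants: 3 (Z)-1,4-bis[(3,4-dimethoxybenzyl)oxy]but-2-ene
Product: 5 (1R,2R)-1-(3,4-dimethoxyphenyl)-2-{[(3,4-dimethoxybenzyl)oxy]methyl}but-3-en-1-ol (syn), via benzylic lithio ether 4 (not isolated)
Conditions: t-BuLi, (S,S)-t-Bu-box [2,2'-(propane-2,2-diyl)bis((4S)-4-tert-butyl-4,5-dihydrooxazole)], hexane/Et2O, −78 °C; then H2O
Reagents that add atoms: none
Why: In this enantioselective [2,3]-Wittig rearrangement the bis(oxazoline)–t-BuLi complex removes one benzylic proton next to oxygen, the lithio ether 4 rearranges suprafacially through a five-membered envelope transition state in which the Z-alkene and the exo aryl group enforce the syn relation of the carbinol and allylic centres, the ligand on lithium decides the absolute sense, and ligand-controlled rearrangements of this kind are known for (Z)-4-oxygenated but-2-enyl benzyl ethers.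

**Step 3**
Reactants: 5 syn homoallylic alcohol
Product: 6 (1R,2R)-1-(3,4-dimethoxyphenyl)-3-[(3,4-dimethoxybenzyl)oxy]-2-(oxiran-2-yl)propan-1-ol (both epimers at the oxirane carbon)
Conditions: mCPBA, CH2Cl2, 0 °C to rt; basic wash
Reagents that add atoms: mCPBA, O=C(OO)c1cccc(Cl)c1
Why: Prilezhaev epoxidation attacks the only alkene while the arenes, ethers and alcohol are inert to the peracid at this temperature, and the configuration of the new oxirane carbon is of no consequence because this carbon becomes the carbonyl carbon in step 5.

**Step 4**
Reactants: 6 epoxy alcohol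
Product: 7 (4S,5R)-5-(3,4-dimethoxyphenyl)-4-{[(3,4-dimethoxybenzyl)oxy]methyl}oxolan-3-ol (4,5-cis, both C3 epimers)
Conditions: CSA (10 mol %), CH2Cl2, 0 °C
Reagents that add atoms: none
Why: Acid-catalysed intramolecular opening of a 3,4-epoxy alcohol at its unsubstituted terminus (5-endo mode, known to be preferred to 4-exo oxetane formation under acid) by the benzylic hydroxyl group forms the O–CH2 bond of the first oxolane without breaking any bond at the two existing stereocentres, so the syn relation of 5 is carried over as the 4,5-cis relation of 7.

**Step 5**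
Reactants: 7 oxolan-3-ol
Product: 8 (4R,5R)-5-(3,4-dimethoxyphenyl)-4-{[(3,4-dimethoxybenzyl)oxy]methyl}oxolan-3-one (4,5-cis)
Conditions: Dess–Martin periodinane, CH2Cl2, 0 °C to rt; short neutral work-up, used at once
Reagents that add atoms: none
Why: Dess–Martin oxidation of the single free secondary alcohol runs without amine base, which should keep the kinetically trapped cis ketone from epimerising at C4 and from β-elimination of either alkoxy group, and it merges both carbinol epimers into one compound.

**Step 6**
Reactants: 8 4,5-cis oxolan-3-one
Product: 10 (+)-gmelinol, via 1,5-biradical 9 (not isolated)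
Conditions: hν (medium-pressure Hg lamp, Pyrex, λ > 290 nm), degassed benzene, 0.01 M, 15–20 °C
Reagents that add atoms: none
Why: n→π* excitation of the ring carbonyl of 8 gives an oxygen-radical-like state that has no γ-hydrogen to take (the γ atom of the side chain is the ether oxygen and the ring C5–H cannot reach the carbonyl oxygen), so it abstracts a δ-hydrogen of the veratryl CH2 through a seven-membered transition state, a C–H bond weakened by both the aryl group and the oxygen, and gives the 1,5-biradical 9. Radical–radical recombination in 9 forms the C3–C3a bond and closes the second oxolane (1,5-biradical closure to a five-membered ring), so that the tertiary alcohol, the fully substituted carbon and the benzylic centre arise together without any reagent. The closest known reaction type is the Norrish–Yang photocyclisation of β-alkoxy ketones by δ-hydrogen abstraction to oxolan-3-ols, which is known for 4-(benzyloxymethyl)oxolan-3-ones. C3a is controlled by the tether: the CH2–O–CH arm hangs from C4 of 8 (C6a of 10) and can reach only the carbonyl face syn to it, which gives the cis-fused bicycle with OH cis to H-6a, the very face that an external nucleophile would avoid because the cis aryl group shields it. C3 is controlled in the closure of the freely rotating benzylic radical, whose aryl group turns to the convex (exo) side, away from the concave pocket that already holds the endo aryl group at C6. The step needs δ-abstraction to outrun α-cleavage (Norrish type I) and enolisation at C4, which is secured by the doubly activated C–H donor held next to the carbonyl group, by neutral degassed benzene and by the Pyrex filter that keeps most light away from the veratryl chromophores.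

**Compound list**

1 | (Z)-but-2-ene-1,4-diol | OC/C=C\CO | starting material
2 | 3,4-dimethoxybenzyl chloride | COc1ccc(CCl)cc1OC | starting material
3 | (Z)-1,4-bis[(3,4-dimethoxybenzyl)oxy]but-2-ene | COc1ccc(COC/C=C\COCc2ccc(OC)c(OC)c2)cc1OC | intermediate
4 | benzylic lithio ether of 3 (ligand-bound, not isolated) | COc1ccc(C([Li])OC/C=C\COCc2ccc(OC)c(OC)c2)cc1OC | intermediate
5 | (1R,2R)-1-(3,4-dimethoxyphenyl)-2-{[(3,4-dimethoxybenzyl)oxy]methyl}but-3-en-1-ol | COc1ccc(COC[C@H]([C@@H](O)c2ccc(OC)c(OC)c2)C=C)cc1OC | intermediate
6 | (1R,2R)-1-(3,4-dimethoxyphenyl)-3-[(3,4-dimethoxybenzyl)oxy]-2-(oxiran-2-yl)propan-1-ol, oxirane epimers | COc1ccc(COC[C@H]([C@@H](O)c2ccc(OC)c(OC)c2)C3CO3)cc1OC | intermediate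
7 | (4S,5R)-5-(3,4-dimethoxyphenyl)-4-{[(3,4-dimethoxybenzyl)oxy]methyl}oxolan-3-ol, 4,5-cis, C3 epimers | COc1ccc(COC[C@@H]2[C@H](c3ccc(OC)c(OC)c3)OCC2O)cc1OC | intermediate
8 | (4R,5R)-5-(3,4-dimethoxyphenyl)-4-{[(3,4-dimethoxybenzyl)oxy]methyl}oxolan-3-one, 4,5-cis | COc1ccc(COC[C@@H]2[C@H](c3ccc(OC)c(OC)c3)OCC2=O)cc1OC | intermediate
9 | 1,5-biradical (ketyl carbon C3 of the ring and benzylic ether carbon, not isolated) | COc1ccc([CH]OC[C@@H]2[C@H](c3ccc(OC)c(OC)c3)OC[C]2O)cc1OC | intermediate
10 | (+)-gmelinol, (3R,3aS,6R,6aR)-3,6-bis(3,4-dimethoxyphenyl)-3,4,6,6a-tetrahydro-1H-furo[3,4-c]furan-3a-ol | COc1ccc([C@H]2OC[C@@H]3[C@H](c4ccc(OC)c(OC)c4)OC[C@]23O)cc1OC | target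

**Total step count:** 6. **Longest linear sequence:** 6.

**Steps most likely to fail**

**Step 6.**
- What may go wrong: α-cleavage of the α-alkoxy ketone, return of the hydrogen atom within the biradical, loss of the cis relation at C4 by enolisation or by cleavage and recombination, filtering of the light by the aryl groups, and weak exo/endo discrimination at C3.
- Fallback: a ground-state route that closes the same ring through its C–O bond. It sets out from 8 and 2 and returns at 10.
- Compound 2 is converted with Mg into 3,4-dimethoxybenzylmagnesium chloride F1. After transmetalation with CeCl3 (THF, −78 °C), this adds to 8 from the open face to give the tertiary benzyl carbinol F2.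
- Dehydration with the Burgess reagent, a syn elimination toward the benzylic hydrogen, gives the exocyclic benzylidene oxolane F3.
- OsO4/NMO attacks F3 from the face opposite to the cis aryl group and side chain. This puts the tertiary hydroxyl group on the face required in the target and gives the vicinal diol F4.
- MsCl/Et3N (CH2Cl2, −20 °C) activates the electron-rich secondary benzylic alcohol. The oxygen of the veratryl ether then closes the oxolane and loses its veratryl group (debenzylative cycloetherification), the aryl group settles exo, and 10 results.

**Step 2.**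
- What may go wrong: incomplete enantiofacial discrimination by the ligand, 1,4-elimination to an alkoxydiene after allylic deprotonation, a competing [1,2]-shift, and ring lithiation ortho to a methoxy group.
- Fallback: rearrangement with an achiral base followed by resolution through covalent diastereomers. It sets out from 3 and returns at 5.
- n-BuLi in THF at −78 °C should give the syn alcohol as a racemate, that is 5 together with the (1S,2S)-alcohol F5.
- Esterification with (S)-O-methylmandelic acid (DCC, DMAP) gives the (S)-O-methylmandelate of the (1R,2R)-alcohol F6 and the (S)-O-methylmandelate of the (1S,2S)-alcohol F7. These are separated by chromatography or crystallisation and also allow the absolute configuration to be checked.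
- LiOH in THF/H2O cleaves F6 and returns 5.

**Step 4.**
- What may go wrong: attack at the inner oxirane carbon (4-exo), participation of the veratryl ether oxygen with loss of the veratryl group, and ionisation at the electron-rich benzylic carbinol.
- Fallback: the O–C bond is made by vinyl transfer and the ring by metathesis, with no epoxide and no acid. It sets out from 5 and returns at 7.
- Pd(OCOCF3)2/4,7-diphenyl-1,10-phenanthroline-catalysed vinyl transfer from butyl vinyl ether gives the O-vinyl ether F8.
- Ring-closing metathesis with a second-generation ruthenium benzylidene catalyst gives the (2R,3R)-2,3-dihydrofuran F9.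
- Hydroboration–oxidation (BH3·THF; then NaOH, H2O2) places the hydroxyl group β to the ring oxygen and gives 7.

**Further compounds**

F1 | step 6 | 3,4-dimethoxybenzylmagnesium chloride | COc1ccc(C[Mg]Cl)cc1OC
F2 | step 6 | tertiary benzyl carbinol: 3-(3,4-dimethoxybenzyl) adduct of 8, OH cis to the C4 side chain | COc1ccc(COC[C@@H]2[C@H](c3ccc(OC)c(OC)c3)OC[C@@]2(O)Cc4ccc(OC)c(OC)c4)cc1OC
F3 | step 6 | exocyclic benzylidene oxolane (alkene geometry not fixed) | COc1ccc(COC[C@@H]2[C@H](c3ccc(OC)c(OC)c3)OCC2=Cc4ccc(OC)c(OC)c4)cc1OC
F4 | step 6 | vicinal diol, tertiary OH trans to the C4 side chain, benzylic carbinol configuration not fixed | COc1ccc(COC[C@@H]2[C@H](c3ccc(OC)c(OC)c3)OC[C@]2(O)C(O)c4ccc(OC)c(OC)c4)cc1OC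
F5 | step 2 | (1S,2S)-1-(3,4-dimethoxyphenyl)-2-{[(3,4-dimethoxybenzyl)oxy]methyl}but-3-en-1-ol | COc1ccc(COC[C@@H]([C@H](O)c2ccc(OC)c(OC)c2)C=C)cc1OC
F6 | step 2 | (S)-O-methylmandelate of the (1R,2R)-alcohol | COc1ccc(COC[C@H]([C@@H](OC(=O)[C@@H](OC)c2ccccc2)c3ccc(OC)c(OC)c3)C=C)cc1OC
F7 | step 2 | (S)-O-methylmandelate of the (1S,2S)-alcohol | COc1ccc(COC[C@@H]([C@H](OC(=O)[C@@H](OC)c2ccccc2)c3ccc(OC)c(OC)c3)C=C)cc1OC
F8 | step 4 | O-vinyl ether of 5 | COc1ccc(COC[C@H]([C@@H](OC=C)c2ccc(OC)c(OC)c2)C=C)cc1OC
F9 | step 4 | (2R,3R)-2-(3,4-dimethoxyphenyl)-3-{[(3,4-dimethoxybenzyl)oxy]methyl}-2,3-dihydrofuran | COc1ccc(COC[C@@H]2[C@H](c3ccc(OC)c(OC)c3)OC=C2)cc1OC
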